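Ring A (the monohydroxy ring) is cut at C-3–C-4 and C-1–C-6 (carotenoid numbering) into two acyclic three-carbon units. Its carbinol C-3, methylene C-4 and C-5=C-6 double bond form a homoallylic alcohol, and quaternary C-1 sits on alkyne-bearing C-6. One Lewis-acid operation therefore joins a β-methoxy aldehyde to a skipped dienyne phosphonate: carbonyl-ene reaction (C-3–C-4), then ether ionisation and 6-endo cation–olefin closure (C-1–C-6), giving the complete C15 end group. Lipase resolution sets C-3. Ring B comes from ketoisophorone by acetylide addition and a carbonate-directed allylic transposition. The halves are joined through the C10 dialdehyde by Horner–Wadsworth–Emmons and Wittig olefinations.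

Key step: step 4

Remark on the chemistry: positions are given in carotenoid numbering (ring A C-1 to C-6 with the hydroxyl at C-3, chain C-7 to C-15, primed locants for the diol half); 1, 3, 4, 11 and 15 are taken to be commercial, and the hindered 11'Z isomer from the last olefination is assumed to relax thermally to all-E without change at the 9 and 9' double bonds.

Step 1
Reactants: 1 3-methoxy-3-methylbutan-1-ol
Product: 2 3-methoxy-3-methylbutanal
Conditions: TEMPO (0.1 equiv), PhI(OAc)2 (1.1 equiv), CH2Cl2, rt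
Reagents that add atoms: none
Why: Oxoammonium (TEMPO) oxidation of the primary alcohol stops at the aldehyde under near-neutral conditions, which avoids β-elimination of methanol.

Step 2
Reactants: 3 (2E)-3-methylpent-2-en-4-yn-1-ol; 4 3-chloro-2-methylprop-1-ene
Product: 5 (2E)-3,7-dimethylocta-2,7-dien-4-yn-1-ol
Conditions: CuI (0.1 equiv), NaI (0.2 equiv), K2CO3 (1.5 equiv), DMF, rt
Reagents that add atoms: none
Why: Copper-acetylide allylation of the terminal alkyne with the allylic chloride should give the skipped enyne, the mild carbonate base leaving the hydroxyl, the E double bond and the doubly activated CH2 untouched.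

Step 3
Reactants: 5 (2E)-3,7-dimethylocta-2,7-dien-4-yn-1-ol
Product: 7 diethyl [(2E)-3,7-dimethylocta-2,7-dien-4-yn-1-yl]phosphonate, via allyl diethyl phosphite 6 (not isolated)
Conditions: P(OEt)3 (3 equiv), ZnI2 (1.5 equiv), THF, reflux
Reagents that add atoms: triethyl phosphite CCOP(OCC)OCC
Why: Transesterification to the mixed phosphite followed by ZnI2-promoted Michaelis–Arbuzov-type rearrangement should turn the primary allylic alcohol directly into the phosphonate, with phosphorus at the primary carbon and the E geometry kept.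

Step 4
Reactants: 7 diethyl [(2E)-3,7-dimethylocta-2,7-dien-4-yn-1-yl]phosphonate; 2 3-methoxy-3-methylbutanal
Product: 9 diethyl [(2E)-5-(4-hydroxy-2,6,6-trimethylcyclohex-1-en-1-yl)-3-methylpent-2-en-4-yn-1-yl]phosphonate (racemic), via ene-adduct aluminium alkoxide 8 (not isolated)
Conditions: 2 (1.1 equiv), Me2AlCl (2.5 equiv), CH2Cl2, −78 → −40 °C; then MeAlCl2 (2 equiv), −40 → 0 °C, same flask; aq. HCl work-up
Reagents that add atoms: none
Why: Proposed new method: Me2AlCl activates the chelating β-methoxy aldehyde 2, whose carbonyl carbon is attacked by the CH2 terminus of the 1,1-disubstituted alkene of 7 in a Lewis-acid carbonyl-ene (Prins-type) reaction; the allylic and propargylic hydrogen passes to oxygen, so the C-3–C-4 bond forms and the double bond moves to C-5=C-6 in conjugation with the alkyne (8). The stronger MeAlCl2 then ionises the tertiary methyl ether, and the C-1 cation alkylates C-6 of the enyne double bond in a 6-endo-trig cation–olefin closure (C-1–C-6), after which loss of the C-6 proton restores the tetrasubstituted alkene conjugated to the triple bond. The closest known reaction types are the alkylaluminium chloride-mediated ene reaction of aldehydes with 1,1-disubstituted alkenes and the pseudoionone-to-β-ionone cyclisation; their combination into one [3+3] annulation that uses a β-alkoxy aldehyde as 1,3-dielectrophile is the untested part. The only stereocentre, C-3, arises in the intermolecular ene stage without control, so 9 is racemic and C-3 is set by the resolution of step 5. The step needs proton transfer from the propargylic CH2 and not from the methyl group (favoured by the acidity of that hydrogen and the conjugation gained), ene reaction before ether ionisation (secured by the weaker first Lewis acid at −78 °C) and 6-endo over 5-exo closure (tertiary cation, no vicinal quaternary centres).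

Step 5
Reactants: 9 diethyl [(2E)-5-(4-hydroxy-2,6,6-trimethylcyclohex-1-en-1-yl)-3-methylpent-2-en-4-yn-1-yl]phosphonate (racemic)
Product: 10 diethyl {(2E)-5-[(4R)-4-acetoxy-2,6,6-trimethylcyclohex-1-en-1-yl]-3-methylpent-2-en-4-yn-1-yl}phosphonate
Conditions: lipase PS (Burkholderia cepacia, immobilised), vinyl acetate (3 equiv), t-BuOMe, 30 °C, stopped near half conversion
Reagents that add atoms: vinyl acetate C=COC(C)=O
Why: Lipase-catalysed kinetic resolution by irreversible transesterification should, by the empirical size rule for secondary alcohols (C-2/C-1 arm large, C-4/C-5 arm medium), acetylate the (3R)-alcohol, which fixes C-3 and leaves the acetate as protecting group.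

Step 6
Reactants: 10 diethyl {(2E)-5-[(4R)-4-acetoxy-2,6,6-trimethylcyclohex-1-en-1-yl]-3-methylpent-2-en-4-yn-1-yl}phosphonate; 11 (2E,4E,6E)-2,7-dimethylocta-2,4,6-trienedial
Product: 13 (2E,4E,6E,8E,10E)-13-[(4R)-4-acetoxy-2,6,6-trimethylcyclohex-1-en-1-yl]-2,7,11-trimethyltrideca-2,4,6,8,10-pentaen-12-ynal, via sodium phosphonate carbanion 12 (not isolated)
Conditions: NaN(SiMe3)2 (1.05 equiv), THF, −78 °C; then added to 11 (3 equiv), −78 → 0 °C
Reagents that add atoms: none
Why: Horner–Wadsworth–Emmons olefination of the allylic phosphonate carbanion with an excess of the symmetrical dialdehyde should give the mono-adduct with E geometry at the new C-11=C-12 bond, the amide base deprotonating the phosphonate faster than the acetate.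

Step 7
Reactants: 3 (2E)-3-methylpent-2-en-4-yn-1-ol
Product: 14 tert-butyl(dimethyl){[(2E)-3-methylpent-2-en-4-yn-1-yl]oxy}silane
Conditions: TBSCl (1.1 equiv), imidazole (1.5 equiv), CH2Cl2, 0 °C → rt
Reagents that add atoms: tert-butyldimethylsilyl chloride CC(C)(C)[Si](C)(C)Cl
Why: Standard silylation protects the primary alcohol for the acetylide chemistry.

Step 8
Reactants: 15 2,6,6-trimethylcyclohex-2-ene-1,4-dione (ketoisophorone)
Product: 16 (4S)-4-hydroxy-2,6,6-trimethylcyclohex-2-en-1-one
Conditions: RuCl(p-cymene)[(S,S)-TsDPEN] (0.5 mol %), i-PrOH, rt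
Reagents that add atoms: none
Why: Asymmetric transfer hydrogenation should reduce only the unhindered enone carbonyl (the other is flanked by the gem-dimethyl and methyl-bearing carbons), and the (S,S)-ligand is expected to give the (S)-carbinol as with other alkenyl ketones, which sets C-3'.

Step 9
Reactants: 16 (4S)-4-hydroxy-2,6,6-trimethylcyclohex-2-en-1-one; 14 tert-butyl(dimethyl){[(2E)-3-methylpent-2-en-4-yn-1-yl]oxy}silane
Product: 19 tert-butyl (1S)-4-[(3E)-5-(tert-butyldimethylsilyloxy)-3-methylpent-3-en-1-yn-1-yl]-4-hydroxy-3,5,5-trimethylcyclohex-2-en-1-yl carbonate (both epimers at the tertiary carbinol), via lithium acetylide 17 (not isolated), via dilithium dialkoxide 18 (not isolated)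
Conditions: 14 (2.1 equiv), n-BuLi (2.05 equiv), THF, −78 °C; 16, −78 → 0 °C; then Boc2O (1.2 equiv), −78 °C → rt; aq. NH4Cl
Reagents that add atoms: di-tert-butyl dicarbonate CC(C)(C)OC(=O)OC(=O)OC(C)(C)C
Why: 1,2-Addition of the lithium acetylide to the hindered enone carbonyl (the first equivalent of 17 deprotonates the hydroxyl and returns 14) is followed by acylation of the unhindered secondary alkoxide only, and the configuration of the new tertiary carbinol is irrelevant because that centre is ionised in step 10.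

Step 10
Reactants: 19 tert-butyl (1S)-4-[(3E)-5-(tert-butyldimethylsilyloxy)-3-methylpent-3-en-1-yn-1-yl]-4-hydroxy-3,5,5-trimethylcyclohex-2-en-1-yl carbonate
Product: 20 tert-butyl(dimethyl){[(2E)-3-methyl-5-[(3R,4S)-3,4-(carbonyldioxy)-2,6,6-trimethylcyclohex-1-en-1-yl]pent-2-en-4-yn-1-yl]oxy}silane (cis-fused cyclic carbonate)
Conditions: BF3·OEt2 (0.3 equiv), 4 Å molecular sieves, CH2Cl2, −40 → 0 °C
Reagents that add atoms: none
Why: Acid ionises the tertiary allylic and propargylic alcohol to a delocalised cation that is captured at C-4' by the carbonyl oxygen of the neighbouring tert-butyl carbonate (SN1' allylic transposition with neighbouring-group participation, loss of isobutene); the five-membered carbonate can only be cis-fused, so the C-4' oxygen is delivered cis to the C-3' oxygen from either epimer of 19 and the double bond moves into conjugation with the alkyne.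

Step 11
Reactants: 20 tert-butyl(dimethyl){[(2E)-3-methyl-5-[(3R,4S)-3,4-(carbonyldioxy)-2,6,6-trimethylcyclohex-1-en-1-yl]pent-2-en-4-yn-1-yl]oxy}silane
Product: 22 {(2E)-3-methyl-5-[(3R,4S)-3,4-(carbonyldioxy)-2,6,6-trimethylcyclohex-1-en-1-yl]pent-2-en-4-yn-1-yl}triphenylphosphonium bromide, via allylic alcohol 21 (not isolated)
Conditions: Ph3P·HBr (1.3 equiv), MeOH, rt
Reagents that add atoms: triphenylphosphine hydrobromide [Br-].[PH+](c1ccccc1)(c1ccccc1)c1ccccc1
Why: Acidic methanolysis of the primary silyl ether releases the allylic alcohol, which the same reagent converts into the allylic phosphonium salt (the standard end-group Wittig salt formation), the cyclic carbonate being stable to the weakly acidic medium.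

Step 12
Reactants: 22 {(2E)-3-methyl-5-[(3R,4S)-3,4-(carbonyldioxy)-2,6,6-trimethylcyclohex-1-en-1-yl]pent-2-en-4-yn-1-yl}triphenylphosphonium bromide; 13 (2E,4E,6E,8E,10E)-13-[(4R)-4-acetoxy-2,6,6-trimethylcyclohex-1-en-1-yl]-2,7,11-trimethyltrideca-2,4,6,8,10-pentaen-12-ynal
Product: 25 (all-E)-(3R,3'S,4'R)-7,8,7',8'-tetradehydro-β,β-carotene-3,3',4'-triol (CNP0323983.1), via phosphorus ylide 23 (not isolated), via protected C40 carotenoid 24 (not isolated)
Conditions: 22 (1.2 equiv), NaOMe (6 equiv), MeOH/CH2Cl2, 0 °C → rt; then EtOAc, reflux, dark (11'Z → E); crystallisation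
Reagents that add atoms: none
Why: Wittig olefination of the allylic ylide with the apo-aldehyde closes the C40 chain at C-11'=C-12', the excess methoxide then cleaves the acetate and the cyclic carbonate in the same flask, and heating should convert the hindered 11'Z isomer into the all-E triol.

Compound list
1 | 3-methoxy-3-methylbutan-1-ol | COC(C)(C)CCO | starting material
2 | 3-methoxy-3-methylbutanal | COC(C)(C)CC=O | intermediate
3 | (2E)-3-methylpent-2-en-4-yn-1-ol | C#C/C(C)=C/CO | starting material
4 | 3-chloro-2-methylprop-1-ene (methallyl chloride) | CC(=C)CCl | starting material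
5 | (2E)-3,7-dimethylocta-2,7-dien-4-yn-1-ol | CC(=C)CC#C/C(C)=C/CO | intermediate
6 | diethyl (2E)-3,7-dimethylocta-2,7-dien-4-yn-1-yl phosphite | CC(=C)CC#C/C(C)=C/COP(OCC)OCC | intermediate (not isolated)
7 | diethyl [(2E)-3,7-dimethylocta-2,7-dien-4-yn-1-yl]phosphonate | CC(=C)CC#C/C(C)=C/CP(=O)(OCC)OCC | intermediate
8 | chloro(methyl)aluminium alkoxide of diethyl [(2E)-9-hydroxy-11-methoxy-3,7,11-trimethyldodeca-2,6-dien-4-yn-1-yl]phosphonate (ene adduct; racemic; 6E/6Z mixture) | COC(C)(C)CC(O[Al](C)Cl)CC(C)=CC#C/C(C)=C/CP(=O)(OCC)OCC | intermediate (not isolated)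
9 | diethyl [(2E)-5-(4-hydroxy-2,6,6-trimethylcyclohex-1-en-1-yl)-3-methylpent-2-en-4-yn-1-yl]phosphonate (racemic) | CC1=C(C#C/C(C)=C/CP(=O)(OCC)OCC)C(C)(C)CC(O)C1 | intermediate
10 | diethyl {(2E)-5-[(4R)-4-acetoxy-2,6,6-trimethylcyclohex-1-en-1-yl]-3-methylpent-2-en-4-yn-1-yl}phosphonate | CC1=C(C#C/C(C)=C/CP(=O)(OCC)OCC)C(C)(C)C[C@H](OC(C)=O)C1 | intermediate
11 | (2E,4E,6E)-2,7-dimethylocta-2,4,6-trienedial (C10 dialdehyde) | O=C/C(C)=C/C=C/C=C(C)/C=O | starting material
12 | sodium salt of the C-11 carbanion of 10 | [Na+].CC1=C(C#C/C(C)=C/[CH-]P(=O)(OCC)OCC)C(C)(C)C[C@H](OC(C)=O)C1 | intermediate (not isolated)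
13 | (2E,4E,6E,8E,10E)-13-[(4R)-4-acetoxy-2,6,6-trimethylcyclohex-1-en-1-yl]-2,7,11-trimethyltrideca-2,4,6,8,10-pentaen-12-ynal (C25 apo-aldehyde) | CC1=C(C#C/C(C)=C/C=C/C(C)=C/C=C/C=C(C)/C=O)C(C)(C)C[C@H](OC(C)=O)C1 | intermediate
14 | tert-butyl(dimethyl){[(2E)-3-methylpent-2-en-4-yn-1-yl]oxy}silane | C#C/C(C)=C/CO[Si](C)(C)C(C)(C)C | intermediate
15 | 2,6,6-trimethylcyclohex-2-ene-1,4-dione (ketoisophorone) | CC1=CC(=O)CC(C)(C)C1=O | starting material
16 | (4S)-4-hydroxy-2,6,6-trimethylcyclohex-2-en-1-one | CC1=C[C@@H](O)CC(C)(C)C1=O | intermediate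
17 | lithium acetylide of 14 | [Li]C#C/C(C)=C/CO[Si](C)(C)C(C)(C)C | intermediate (not isolated)
18 | dilithium salt of (4S)-1-[(3E)-5-(tert-butyldimethylsilyloxy)-3-methylpent-3-en-1-yn-1-yl]-2,6,6-trimethylcyclohex-2-ene-1,4-diol (both C-1 epimers) | CC1=C[C@@H](O[Li])CC(C)(C)C1(O[Li])C#C/C(C)=C/CO[Si](C)(C)C(C)(C)C | intermediate (not isolated)
19 | tert-butyl (1S)-4-[(3E)-5-(tert-butyldimethylsilyloxy)-3-methylpent-3-en-1-yn-1-yl]-4-hydroxy-3,5,5-trimethylcyclohex-2-en-1-yl carbonate (both epimers at the tertiary carbinol) | CC1=C[C@@H](OC(=O)OC(C)(C)C)CC(C)(C)C1(O)C#C/C(C)=C/CO[Si](C)(C)C(C)(C)C | intermediate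
20 | tert-butyl(dimethyl){[(2E)-3-methyl-5-[(3R,4S)-3,4-(carbonyldioxy)-2,6,6-trimethylcyclohex-1-en-1-yl]pent-2-en-4-yn-1-yl]oxy}silane (cis-fused cyclic carbonate) | CC(C)(C)[Si](C)(C)OC/C=C(\C)C#CC1=C(C)[C@@H](OC(=O)O2)[C@@H]2CC1(C)C | intermediate
21 | (2E)-3-methyl-5-[(3R,4S)-3,4-(carbonyldioxy)-2,6,6-trimethylcyclohex-1-en-1-yl]pent-2-en-4-yn-1-ol | OC/C=C(\C)C#CC1=C(C)[C@@H](OC(=O)O2)[C@@H]2CC1(C)C | intermediate (not isolated)
22 | {(2E)-3-methyl-5-[(3R,4S)-3,4-(carbonyldioxy)-2,6,6-trimethylcyclohex-1-en-1-yl]pent-2-en-4-yn-1-yl}triphenylphosphonium bromide | [Br-].c1ccccc1[P+](c1ccccc1)(c1ccccc1)C/C=C(\C)C#CC1=C(C)[C@@H](OC(=O)O2)[C@@H]2CC1(C)C | intermediate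
23 | triphenylphosphonium ylide of 22 | c1ccccc1P(c1ccccc1)(c1ccccc1)=C/C=C(\C)C#CC1=C(C)[C@@H](OC(=O)O2)[C@@H]2CC1(C)C | intermediate (not isolated)
24 | (3R,3'S,4'R)-3-acetoxy-3',4'-(carbonyldioxy)-7,8,7',8'-tetradehydro-β,β-carotene (11'E/11'Z mixture) | CC1=C(C#C/C(C)=C/C=C/C(C)=C/C=C/C=C(\C)C=C/C=C(\C)C#CC2=C(C)[C@@H](OC(=O)O3)[C@@H]3CC2(C)C)C(C)(C)C[C@H](OC(C)=O)C1 | intermediate (not isolated)
25 | (all-E)-(3R,3'S,4'R)-7,8,7',8'-tetradehydro-β,β-carotene-3,3',4'-triol (CNP0323983.1) | CC1=C(C#C/C(C)=C/C=C/C(C)=C/C=C/C=C(C)/C=C/C=C(\C)C#CC2=C(C)[C@@H](O)[C@@H](O)CC2(C)C)C(C)(C)C[C@H](O)C1 | target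

Total step count: 12.
Longest linear sequence: 6 steps (steps 2, 3, 4, 5, 6 and 12, from 3).

Steps most likely to fail

Step 4 (Proposed new method). In the ene stage the proton may be lost from the methyl group instead of the propargylic methylene, or the tertiary ether may ionise before the aldehyde has reacted and shed methanol; either diverts material from ring closure, and the final proton loss may give double-bond isomers. The fallback uses known chemistry, sets out from 2 and 3 and returns at 9. Zinc-mediated Barbier propargylation of 2 with propargyl bromide gives racemic 6-methoxy-6-methylhept-1-yn-4-ol F1. Zirconium-catalysed methylalumination (Me3Al, Cp2ZrCl2) followed by I2 gives (1E)-1-iodo-6-methoxy-2,6-dimethylhept-1-en-4-ol F2. Sonogashira coupling (Pd(PPh3)4, CuI, Et3N) with diethyl [(2E)-3-methylpent-2-en-4-yn-1-yl]phosphonate F3, made from 3 by the method of step 3, gives diethyl [(2E,6E)-9-hydroxy-11-methoxy-3,7,11-trimethyldodeca-2,6-dien-4-yn-1-yl]phosphonate F4, in which the trisubstituted double bond is already in place. A separate MeAlCl2-induced cation–olefin cyclisation of F4 then gives 9.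

Step 10. The propargylic cation may rearrange to an enone (Meyer–Schuster pathway), lose a proton to a cross-conjugated triene, or the Boc group may be lost before it captures the cation. The fallback sets out from 19 and returns at 20. The hydroxyl is moved without a free cation by the 1,3-transposition catalysed by Ph3SiOReO3, giving tert-butyl (1S)-4-[(3E)-5-(tert-butyldimethylsilyloxy)-3-methylpent-3-en-1-yn-1-yl]-2-hydroxy-3,5,5-trimethylcyclohex-3-en-1-yl carbonate F5 as an epimer mixture at the new carbinol. MnO2 oxidises it to tert-butyl (1S)-4-[(3E)-5-(tert-butyldimethylsilyloxy)-3-methylpent-3-en-1-yn-1-yl]-3,5,5-trimethyl-2-oxocyclohex-3-en-1-yl carbonate F6. Reduction with LiBH(s-Bu)3 from the face opposite the carbonate should give the cis alkoxide, which closes onto the Boc carbonyl with loss of tert-butoxide to give 20.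

Step 5. The enzyme may discriminate poorly between the two ring arms, which both begin with CH2, so that the acetate is formed with low enantiomeric purity. The fallback sets out from 9 and returns at 10. Esterification of racemic 9 with (S)-O-methylmandelic acid (DCC, DMAP) gives two diastereomeric esters separable by chromatography, the (S)-O-methylmandelate of (3R)-9 F7 and the (S)-O-methylmandelate of (3S)-9 F8. Methanolysis of F7 (K2CO3, MeOH) gives diethyl {(2E)-5-[(4R)-4-hydroxy-2,6,6-trimethylcyclohex-1-en-1-yl]-3-methylpent-2-en-4-yn-1-yl}phosphonate F9, which is acetylated (Ac2O, pyridine) to 10.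

Further compounds
F1 | step 4 | 6-methoxy-6-methylhept-1-yn-4-ol (racemic) | C#CCC(O)CC(C)(C)OC
F2 | step 4 | (1E)-1-iodo-6-methoxy-2,6-dimethylhept-1-en-4-ol (racemic) | COC(C)(C)CC(O)C/C(C)=C/I
F3 | step 4 | diethyl [(2E)-3-methylpent-2-en-4-yn-1-yl]phosphonate | C#C/C(C)=C/CP(=O)(OCC)OCC
F4 | step 4 | diethyl [(2E,6E)-9-hydroxy-11-methoxy-3,7,11-trimethyldodeca-2,6-dien-4-yn-1-yl]phosphonate (racemic) | COC(C)(C)CC(O)C/C(C)=C/C#C/C(C)=C/CP(=O)(OCC)OCC
F5 | step 10 | tert-butyl (1S)-4-[(3E)-5-(tert-butyldimethylsilyloxy)-3-methylpent-3-en-1-yn-1-yl]-2-hydroxy-3,5,5-trimethylcyclohex-3-en-1-yl carbonate (both C-2 epimers) | CC(C)(C)[Si](C)(C)OC/C=C(\C)C#CC1=C(C)C(O)[C@@H](OC(=O)OC(C)(C)C)CC1(C)C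
F6 | step 10 | tert-butyl (1S)-4-[(3E)-5-(tert-butyldimethylsilyloxy)-3-methylpent-3-en-1-yn-1-yl]-3,5,5-trimethyl-2-oxocyclohex-3-en-1-yl carbonate | CC(C)(C)[Si](C)(C)OC/C=C(\C)C#CC1=C(C)C(=O)[C@@H](OC(=O)OC(C)(C)C)CC1(C)C
F7 | step 5 | (S)-O-methylmandelate of (3R)-9 | CC1=C(C#C/C(C)=C/CP(=O)(OCC)OCC)C(C)(C)C[C@H](OC(=O)[C@@H](OC)c2ccccc2)C1
F8 | step 5 | (S)-O-methylmandelate of (3S)-9 | CC1=C(C#C/C(C)=C/CP(=O)(OCC)OCC)C(C)(C)C[C@@H](OC(=O)[C@@H](OC)c2ccccc2)C1
F9 | step 5 | diethyl {(2E)-5-[(4R)-4-hydroxy-2,6,6-trimethylcyclohex-1-en-1-yl]-3-methylpent-2-en-4-yn-1-yl}phosphonate | CC1=C(C#C/C(C)=C/CP(=O)(OCC)OCC)C(C)(C)C[C@H](O)C1
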